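**Retrosynthetic overview**

- Target 19 comes from ester 17 by ester reduction and hydrogenolysis of the benzyl ether on ring B; 17 comes from phenol 16 by O-methylation.
- Ring A is numbered from the carbon bound to the diaryl ether oxygen (position 1): positions 2 and 6 carry methoxy, positions 3 and 5 are CH, position 4 carries propyl. With oxygen on positions 2, 1 and 6 and the alkyl group on position 4, it is the aromatised, methylated form of a 2-aryloxy-5-propylcyclohexane-1,3-dione (14).
- The dione ring is cut at the bond between positions 4 and 5 and at the bond between positions 1 and 6: dimethyl malonate 10 plus aryloxymethyl enone 9 (Michael–Claisen annulation). The crowded bond from oxygen to position 1 is therefore made early as a phenol alkylation at an sp3 carbon (phenol 5 plus chloro enone 8).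
- Ring B is bought as 5-hydroxyvanillin 1. Ring A is the only ring formed (step 6) and is aromatised in step 8.

Key step: step 6

Remark on the chemistry: the target has no stereocentre. Compounds 11 to 15 are racemic and/or enolised mixtures, and all their centres vanish when ring A is aromatised.

**Route**

Step 1
Reactants: 1 5-hydroxyvanillin (3,4-dihydroxy-5-methoxybenzaldehyde)
Product: 2 4-(benzyloxy)-3-hydroxy-5-methoxybenzaldehyde
Conditions: BnBr, Li2CO3, DMF, 45 °C
Reagents that add atoms: benzyl bromide, BrCc1ccccc1
Why: Williamson etherification under weak base; the 4-OH para to the formyl group is the more acidic phenol, so Li2CO3 ionises it selectively and only that oxygen is benzylated.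

Step 2
Reactants: 2 4-(benzyloxy)-3-hydroxy-5-methoxybenzaldehyde; 3 methyl (triphenylphosphoranylidene)acetate
Product: 4 methyl (E)-3-[4-(benzyloxy)-3-hydroxy-5-methoxyphenyl]prop-2-enoate
Conditions: toluene, 80 °C
Reagents that add atoms: none
Why: Wittig olefination with a stabilised ylide, which tolerates the free phenol and should give the E-cinnamate.

Step 3
Reactants: 4 methyl (E)-3-[4-(benzyloxy)-3-hydroxy-5-methoxyphenyl]prop-2-enoate
Product: 5 methyl 3-[4-(benzyloxy)-3-hydroxy-5-methoxyphenyl]propanoate
Conditions: NaBH4, NiCl2·6H2O (cat.), MeOH–THF, 0 °C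
Reagents that add atoms: none
Why: nickel boride conjugate reduction saturates the cinnamate C=C while leaving the benzyl ether, the ester and the phenol untouched.

Step 4
Reactants: 6 butanal; 7 1-chloro-3-(triphenylphosphoranylidene)propan-2-one
Product: 8 (E)-1-chlorohept-3-en-2-one
Conditions: CH2Cl2, reflux (excess butanal)
Reagents that add atoms: none
Why: Wittig olefination with the stabilised chloroacetonyl ylide should give the E-enone and keeps the chloromethyl ketone for the next step.

Step 5
Reactants: 5 methyl 3-[4-(benzyloxy)-3-hydroxy-5-methoxyphenyl]propanoate; 8 (E)-1-chlorohept-3-en-2-one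
Product: 9 methyl 3-{4-(benzyloxy)-3-methoxy-5-[(E)-2-oxohept-3-enyloxy]phenyl}propanoate
Conditions: K2CO3, NaI (cat.), acetone, rt
Reagents that add atoms: none
Why: Williamson etherification (SN2) at the activated alpha-chloro ketone carbon, which should outrun reversible oxa-Michael addition of the phenoxide to the enone; it forms the future bond from the ether oxygen to position 1 of ring A at an sp3 carbon.

Step 6
Reactants: 9 methyl 3-{4-(benzyloxy)-3-methoxy-5-[(E)-2-oxohept-3-enyloxy]phenyl}propanoate; 10 dimethyl malonate
Product: 12 methyl 3-[2-(benzyloxy)-3-methoxy-5-(3-methoxy-3-oxopropyl)phenoxy]-2,4-dioxo-6-propylcyclohexane-1-carboxylate (racemic enolised epimer mixture), via Michael adduct 11 (not isolated)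
Conditions: 10, NaOMe, MeOH, rt; add 9 at 0 °C, then reflux; aq HCl work-up
Reagents that add atoms: none
Why: Preformed sodium dimethyl malonate adds 1,4 to the enone of 9 (bond between positions 4 and 5 of ring A) to give 11, and under the equilibrating methoxide the ketone enolate at the aryloxymethyl carbon (position 1) attacks one malonate ester carbonyl (bond between positions 1 and 6) in a Dieckmann-type acyl substitution, expelling methoxide and ending at the stabilised enolate of the 2-oxy-1,3-dione, which pulls both equilibria forward. The closest known reaction type is the Michael–Claisen annulation of alk-3-en-2-ones with malonate that leads to 5-alkylcyclohexane-1,3-diones. Ring A closes in a 6-(enolendo)-exo-trig mode. The centres at positions 4, 5 and 1 form without control as a racemic, enolised mixture and are all erased in step 8. The step needs 1,4- over 1,2-addition, secured by the soft, reversibly adding malonate anion, and acylation from position 1 only, secured by ring size (the other alpha carbon, position 3, could close only a four-membered ring) and by the aryloxy group that acidifies position 1. The side-chain methyl ester is only an intermolecular acceptor and its exchange with methoxide is degenerate.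

Step 7
Reactants: 12 methyl 3-[2-(benzyloxy)-3-methoxy-5-(3-methoxy-3-oxopropyl)phenoxy]-2,4-dioxo-6-propylcyclohexane-1-carboxylate
Product: 14 3-{4-(benzyloxy)-3-[(2,6-dioxo-4-propylcyclohexyl)oxy]-5-methoxyphenyl}propanoic acid, via diacid 13 (not isolated)
Conditions: aq NaOH, THF, 60 °C; then aq HCl to pH 1, 70 °C
Reagents that add atoms: sodium hydroxide, [Na+].[OH-]
Why: saponification of both methyl esters followed by decarboxylation of the 2-carboxy-1,3-dione (a vinylogous beta-keto acid) on acidification and warming; the dione is protected as its enolate during the basic stage.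

Step 8
Reactants: 14 3-{4-(benzyloxy)-3-[(2,6-dioxo-4-propylcyclohexyl)oxy]-5-methoxyphenyl}propanoic acid
Product: 16 methyl 3-[4-(benzyloxy)-3-(2-hydroxy-6-methoxy-4-propylphenoxy)-5-methoxyphenyl]propanoate, via methyl enol ether 15 (not isolated)
Conditions: I2 (2 equiv), MeOH, reflux; aq Na2S2O3 work-up
Reagents that add atoms: methanol, CO
Why: iodine–methanol oxidative aromatisation of a 2-substituted cyclohexane-1,3-dione: acid-catalysed formation of methyl enol ether 15 (with Fischer esterification of the side-chain acid), alpha'-iodination, loss of HI and tautomerisation should give the resorcinol monomethyl ether; any dimethyl ether formed alongside is already 17 and is carried on.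

Step 9
Reactants: 16 methyl 3-[4-(benzyloxy)-3-(2-hydroxy-6-methoxy-4-propylphenoxy)-5-methoxyphenyl]propanoate
Product: 17 methyl 3-[4-(benzyloxy)-3-(2,6-dimethoxy-4-propylphenoxy)-5-methoxyphenyl]propanoate
Conditions: MeI, K2CO3, acetone, reflux
Reagents that add atoms: iodomethane, CI
Why: Williamson O-methylation of the remaining ring A phenol (and of any side-chain acid that escaped esterification) completes the 2,6-dimethoxy pattern.

Step 10
Reactants: 17 methyl 3-[4-(benzyloxy)-3-(2,6-dimethoxy-4-propylphenoxy)-5-methoxyphenyl]propanoate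
Product: 18 3-[4-(benzyloxy)-3-(2,6-dimethoxy-4-propylphenoxy)-5-methoxyphenyl]propan-1-ol
Conditions: LiAlH4, THF, 0 °C to rt
Reagents that add atoms: none
Why: hydride reduction of the methyl ester to the primary alcohol; the aryl ethers and the benzyl ether are inert to LiAlH4.

Step 11
Reactants: 18 3-[4-(benzyloxy)-3-(2,6-dimethoxy-4-propylphenoxy)-5-methoxyphenyl]propan-1-ol
Product: 19 2-(2,6-dimethoxy-4-propylphenoxy)-4-(3-hydroxypropyl)-6-methoxyphenol (target)
Conditions: H2 (1 atm), Pd/C, EtOAc–MeOH, rt
Reagents that add atoms: none
Why: catalytic hydrogenolysis of the benzyl aryl ether frees the ring B phenol without touching the diaryl ether, the methyl ethers or the alcohol.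

**Compound list**

1 | 5-hydroxyvanillin (3,4-dihydroxy-5-methoxybenzaldehyde) | O=Cc1cc(O)c(O)c(OC)c1 | starting material
2 | 4-(benzyloxy)-3-hydroxy-5-methoxybenzaldehyde | O=Cc1cc(O)c(OCc2ccccc2)c(OC)c1 | intermediate
3 | methyl (triphenylphosphoranylidene)acetate | COC(=O)C=P(c1ccccc1)(c1ccccc1)c1ccccc1 | starting material
4 | methyl (E)-3-[4-(benzyloxy)-3-hydroxy-5-methoxyphenyl]prop-2-enoate | COC(=O)/C=C/c1cc(O)c(OCc2ccccc2)c(OC)c1 | intermediate
5 | methyl 3-[4-(benzyloxy)-3-hydroxy-5-methoxyphenyl]propanoate | COC(=O)CCc1cc(O)c(OCc2ccccc2)c(OC)c1 | intermediate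
6 | butanal | CCCC=O | starting material
7 | 1-chloro-3-(triphenylphosphoranylidene)propan-2-one | O=C(CCl)C=P(c1ccccc1)(c1ccccc1)c1ccccc1 | starting material
8 | (E)-1-chlorohept-3-en-2-one | CCC/C=C/C(=O)CCl | intermediate
9 | methyl 3-{4-(benzyloxy)-3-methoxy-5-[(E)-2-oxohept-3-enyloxy]phenyl}propanoate | CCC/C=C/C(=O)COc1cc(CCC(=O)OC)cc(OC)c1OCc1ccccc1 | intermediate
10 | dimethyl malonate | COC(=O)CC(=O)OC | starting material
11 | dimethyl 2-{1-[2-(benzyloxy)-3-methoxy-5-(3-methoxy-3-oxopropyl)phenoxy]-2-oxoheptan-4-yl}propanedioate (racemic Michael adduct) | CCCC(CC(=O)COc1cc(CCC(=O)OC)cc(OC)c1OCc1ccccc1)C(C(=O)OC)C(=O)OC | intermediate (not isolated)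
12 | methyl 3-[2-(benzyloxy)-3-methoxy-5-(3-methoxy-3-oxopropyl)phenoxy]-2,4-dioxo-6-propylcyclohexane-1-carboxylate (racemic, enolised epimer mixture) | CCCC1CC(=O)C(Oc2cc(CCC(=O)OC)cc(OC)c2OCc2ccccc2)C(=O)C1C(=O)OC | intermediate
13 | 3-[2-(benzyloxy)-5-(2-carboxyethyl)-3-methoxyphenoxy]-2,4-dioxo-6-propylcyclohexane-1-carboxylic acid (diacid, racemic) | CCCC1CC(=O)C(Oc2cc(CCC(=O)O)cc(OC)c2OCc2ccccc2)C(=O)C1C(=O)O | intermediate (not isolated)
14 | 3-{4-(benzyloxy)-3-[(2,6-dioxo-4-propylcyclohexyl)oxy]-5-methoxyphenyl}propanoic acid (enolised) | CCCC1CC(=O)C(Oc2cc(CCC(=O)O)cc(OC)c2OCc2ccccc2)C(=O)C1 | intermediate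
15 | methyl 3-{4-(benzyloxy)-3-methoxy-5-[(2-methoxy-6-oxo-4-propylcyclohex-1-en-1-yl)oxy]phenyl}propanoate (racemic methyl enol ether) | CCCC1CC(=O)C(Oc2cc(CCC(=O)OC)cc(OC)c2OCc2ccccc2)=C(OC)C1 | intermediate (not isolated)
16 | methyl 3-[4-(benzyloxy)-3-(2-hydroxy-6-methoxy-4-propylphenoxy)-5-methoxyphenyl]propanoate | CCCc1cc(O)c(Oc2cc(CCC(=O)OC)cc(OC)c2OCc2ccccc2)c(OC)c1 | intermediate
17 | methyl 3-[4-(benzyloxy)-3-(2,6-dimethoxy-4-propylphenoxy)-5-methoxyphenyl]propanoate | CCCc1cc(OC)c(Oc2cc(CCC(=O)OC)cc(OC)c2OCc2ccccc2)c(OC)c1 | intermediate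
18 | 3-[4-(benzyloxy)-3-(2,6-dimethoxy-4-propylphenoxy)-5-methoxyphenyl]propan-1-ol | CCCc1cc(OC)c(Oc2cc(CCCO)cc(OC)c2OCc2ccccc2)c(OC)c1 | intermediate
19 | 2-(2,6-dimethoxy-4-propylphenoxy)-4-(3-hydroxypropyl)-6-methoxyphenol | CCCc1cc(OC)c(Oc2cc(CCCO)cc(OC)c2O)c(OC)c1 | target

**Step count**

Total: 11 steps. Longest linear sequence: 10 steps (steps 1, 2, 3, 5, 6, 7, 8, 9, 10, 11 from 5-hydroxyvanillin); step 4 is a one-step side branch.

**Steps most likely to fail**

1. Step 6 (Michael–Claisen annulation). The enone may self-condense through its acidic aryloxymethyl position before malonate adds, or the sequence may stall at the open Michael adduct without ring closure. The fallback attaches the aryl ether oxygen to a preformed dione ring. It sets out from phenol 5. Purchased 5-propylcyclohexane-1,3-dione F1 is converted by Regitz diazo transfer (4-acetamidobenzenesulfonyl azide, Et3N, MeCN, 0 °C to rt) into 2-diazo-5-propylcyclohexane-1,3-dione F2. Rh2(OAc)4-catalysed O–H insertion of the derived carbenoid into the phenol of 5 (CH2Cl2, 40 °C) should give methyl 3-{4-(benzyloxy)-3-[(2,6-dioxo-4-propylcyclohexyl)oxy]-5-methoxyphenyl}propanoate F3. F3 is aromatised under the conditions of step 8, and the fallback comes back to the route at 16.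

2. Step 8 (iodine–methanol aromatisation). The HI released may cleave the benzyl ether, iodine may substitute the electron-rich rings, or dehydrogenation may stop short of the arene. The fallback separates enol ether formation from a halogen-free dehydrogenation. It sets out from dione acid 14, which is heated with MeOH and TsOH (cat.) over 3 Å molecular sieves to isolate methyl enol ether 15, the side-chain acid being esterified at the same time. Compound 15 is then dehydrogenated with Pd(OCOCF3)2 (cat.), 2-(dimethylamino)pyridine and TsOH under O2 in DMSO at 80 °C, through a palladium enolate at the alpha' carbon, beta-hydride elimination and tautomerisation. The fallback comes back to the route at 16.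

3. Step 5 (alkylation with the bifunctional chloro enone). Conjugate addition of the phenoxide to the enone, or base-induced oligomerisation of the chloro enone, may compete with substitution at the chloromethyl carbon. The fallback reverses the order of etherification and olefination. It sets out from phenol 5 and ylide 7: O-alkylation of 5 with 7 (K2CO3, NaI cat., DMF, 50 °C) should give the stabilised phosphorane methyl 3-{4-(benzyloxy)-3-methoxy-5-[2-oxo-3-(triphenylphosphoranylidene)propoxy]phenyl}propanoate F4, which offers no Michael acceptor. Wittig olefination of F4 with butanal 6 (toluene, 80 °C) then brings the fallback back to the route at enone 9.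

**Further compounds**

F1 | step 6 | 5-propylcyclohexane-1,3-dione | CCCC1CC(=O)CC(=O)C1
F2 | step 6 | 2-diazo-5-propylcyclohexane-1,3-dione | CCCC1CC(=O)C(=[N+]=[N-])C(=O)C1
F3 | step 6 | methyl 3-{4-(benzyloxy)-3-[(2,6-dioxo-4-propylcyclohexyl)oxy]-5-methoxyphenyl}propanoate | CCCC1CC(=O)C(Oc2cc(CCC(=O)OC)cc(OC)c2OCc2ccccc2)C(=O)C1
F0 | step 8 | none | none
F4 | step 5 | methyl 3-{4-(benzyloxy)-3-methoxy-5-[2-oxo-3-(triphenylphosphoranylidene)propoxy]phenyl}propanoate | COC(=O)CCc1cc(OC)c(OCc2ccccc2)c(OCC(=O)C=P(c2ccccc2)(c2ccccc2)c2ccccc2)c1
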